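**Plan**
Cuts: C9–C11 (side chain off the decalin), C12–C13 (inside the side-chain piece), then C1–C10 and C4–C5 together (ring A off ring B).
Enabling feature: ring B (C5–C10) has oxygen on C6, an sp2 C9, and methyl groups on C8 and on quaternary C10. This is the pattern of 2,6-dimethyl-1,4-benzoquinone fused along C5–C10, and C1–C4 with the gem-dimethyl C4 is 4-methylpenta-1,3-diene.
Forward order: ring B is bought as the quinone and ring A closes on it in one catalytic enantioselective [4+2] step. Ring B is then adjusted (C5, C6, C7/C8), ring A is saturated, C9 becomes an alkenyl triflate, and the C11–C16 chain is joined last by B-alkyl Suzuki–Miyaura coupling.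
Stereochemistry: C10 (and provisionally C5) comes from the chiral oxazaborolidinium catalyst, and C5 is reset to trans by equilibration against C10. C6 and C7 come from α-face attack enforced by the β-axial methyl groups, and 13Z comes from directed trans-hydroalumination of but-2-yn-1-ol.

Key step: step 1

Remark: labdane numbering is used for all bicyclic compounds (decalin C1–C10, C17 on C8, C18/C19 on C4, C20 on C10, chain C11–C16), with β meaning the face of C20.
Assumption: the catalyst antipode is assigned from the α-C–H···O binding picture of cationic oxazaborolidines, which calls for the (R)-diphenylprolinol series to cover the β face of the bound quinone; both antipodes are commercial, so a reversed sense would be met by the mirror-image catalyst with nothing else changed.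

**Step 1**
Reactants: 1 2,6-dimethyl-1,4-benzoquinone; 2 4-methylpenta-1,3-diene
Product: 3 (4aR,8aS)-2,5,5,8a-tetramethyl-4a,5,8,8a-tetrahydronaphthalene-1,4-dione (cis-fused adduct: 5β-H and 10β-CH3; ketones C6 and C9; alkenes C2=C3 and C7=C8)
Conditions: (R)-3,3-diphenyl-1-(o-tolyl)tetrahydro-1H,3H-pyrrolo[1,2-c][1,3,2]oxazaborole (20 mol %), Tf2NH (18 mol %), 2 (5 equiv, freed from 2-methylpenta-1,3-diene with maleic anhydride), CH2Cl2, −78 → −20 °C
Reagents that add atoms: none
Why: The protonated oxazaborolidine binds the quinone carbonyl that is not flanked by methyl groups (future C6) through boron and an α-C–H···O contact, which lowers the LUMO and makes the methyl-bearing β-carbon (future C10) the most electrophilic site. The diene reacts through its gauche s-cis conformer in a concerted but strongly asynchronous [4+2] cycloaddition, and the closest known reaction type is the oxazaborolidinium-catalysed Diels–Alder reaction of methylated benzoquinones with acyclic dienes. Ring A closes as a six-membered carbocycle by suprafacial addition across C5=C10, with C1–C10 forming ahead of C4–C5. C5 and C10 arise together: their cis relation follows from suprafaciality and their absolute sense from the catalyst aryl group, which covers the β face so that the diene arrives from the α face, while endo or exo approach is immaterial because neither diene terminus becomes stereogenic. The regioselectivity needed is secured twice, since the CH2 terminus is the more nucleophilic end (attack there develops tertiary allyl cation character) and the reverse orientation would join CMe2 to the carbon that becomes quaternary. The two ring double bonds of 1 are homotopic, so site selectivity is no issue, and the enedione left in 3 is too hindered for a second addition.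

**Step 2**
Reactants: 3 cis-fused adduct
Product: 4 (4aS,8aS)-2,5,5,8a-tetramethyl-4a,5,8,8a-tetrahydronaphthalene-1,4-dione (trans-fused: 5α-H and 10β-CH3)
Conditions: DBU (0.1 equiv), CH2Cl2, rt; recovered 3 is resubmitted
Reagents that add atoms: none
Why: Base-catalysed epimerisation through the C5 enolate of the C6 ketone (aromatisation is blocked by quaternary C10) should let the ring fusion settle in the trans form, which avoids the clash of the C4 gem-dimethyl group with the concave face of ring B, while the untouched C10 relays the absolute configuration to C5.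

**Step 3**
Reactants: 4 trans-fused enedione
Product: 5 trans-fused 6β-hydroxy-4,4,8,10-tetramethyl-2,7-dien-9-one (5α-H)
Conditions: NaBH4 (1 equiv), CeCl3·7H2O (1 equiv), MeOH, −78 → −40 °C
Reagents that add atoms: none
Why: The Luche 1,2-reduction should pick the C6 carbonyl because C9 is flanked by quaternary C10 and the C8 methyl group, and hydride arrives from the α face, away from the axial C10 and C4β methyl groups, to give the axial 6β-alcohol.

**Step 4**
Reactants: 5 6β-hydroxy enone
Product: 6 trans-fused 6β-acetoxy-4,4,8,10-tetramethyl-2,7-dien-9-one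
Conditions: Ac2O, DMAP, Et3N, CH2Cl2, rt → 40 °C
Reagents that add atoms: acetic anhydride CC(=O)OC(C)=O
Why: DMAP-catalysed acylation esterifies the hindered axial allylic alcohol with retention at C6, and placing the acetate now removes any later need to tell three hydroxyl groups apart.

**Step 5**
Reactants: 6 6β-acetoxy enone
Product: 7 6β-acetoxy-7α,8α-epoxy-4,4,8,10-tetramethyl-2-en-9-one
Conditions: t-BuOOH (decane), DBU, CH2Cl2, 0 °C → rt
Reagents that add atoms: tert-butyl hydroperoxide CC(C)(C)OO
Why: The Weitz–Scheffer nucleophilic epoxidation touches only the electron-poor C7=C8 bond (C2=C3 is inert), and the peroxide anion adds to C7 along the axial α trajectory, anti to the 6β-acetate and the C10 methyl group, so that the 7α,8α-epoxide should result.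

**Step 6**
Reactants: 7 epoxy ketone
Product: 8 6β-acetoxy-7α-hydroxy-4,4,8,10-tetramethyl-2-en-9-one (drawn with the equatorial 8α-methyl group and 8β-H)
Conditions: SmI2 (2.5 equiv), THF/MeOH, −90 °C
Reagents that add atoms: none
Why: Single-electron reduction of the α,β-epoxy ketone by divalent samarium cleaves the C8–O bond of the ketyl, and protonation of the trivalent samarium enolate gives the β-hydroxy ketone with the C7–O bond and its 7α configuration intact, while the C8 centre formed here is erased in step 9.

**Step 7**
Reactants: 8 β-hydroxy ketone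
Product: 9 6β-acetoxy-7α-hydroxy-4,4,8,10-tetramethyl-trans-decalin-9-one
Conditions: H2 (1 atm), 10 % Pd/C, EtOAc, rt
Reagents that add atoms: none
Why: Heterogeneous catalytic hydrogenation saturates the only remaining C=C bond (C2=C3) and creates no stereocentre.

**Step 8**
Reactants: 9 saturated β-hydroxy ketone
Product: 10 6β-acetoxy-7α-(tert-butyldimethylsilyloxy)-4,4,8,10-tetramethyl-trans-decalin-9-one
Conditions: TBSOTf, 2,6-lutidine, CH2Cl2, −78 → 0 °C
Reagents that add atoms: tert-butyldimethylsilyl triflate CC(C)(C)[Si](C)(C)OS(=O)(=O)C(F)(F)F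
Why: Silylation with a silyl triflate and a non-nucleophilic base masks the axial 7α-hydroxyl without triggering retro-aldol cleavage or dehydration of the β-hydroxy ketone.

**Step 9**
Reactants: 10 silyloxy ketone
Product: 11 6β-acetoxy-7α-(tert-butyldimethylsilyloxy)-4,4,8,10-tetramethyl-trans-octal-8-en-9-yl triflate
Conditions: Tf2O (1.5 equiv), 2,6-di-tert-butyl-4-methylpyridine (2 equiv), CH2Cl2, 0 °C → rt
Reagents that add atoms: triflic anhydride O=S(=O)(OS(=O)(=O)C(F)(F)F)C(F)(F)F
Why: Alkenyl triflate formation by O-triflation of the ketone and loss of its only α-hydrogen (C8–H) under hindered-pyridine buffering, a protocol routinely applied to acetoxy ketones next to a quaternary carbon, fixes the tetrasubstituted C8=C9 bond and spares the acetate and the silyl ether.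

**Step 10**
Reactants: 12 but-2-yn-1-ol
Product: 14 (Z)-3-iodobut-2-en-1-ol, via cyclic alkenylalanate 13 (not isolated)
Conditions: NaAlH2(OCH2CH2OCH3)2, THF, 0 °C → rt; EtOAc; then I2, −78 °C → 0 °C
Reagents that add atoms: iodine II
Why: Alkoxide-directed trans-hydroalumination of the propargylic alcohol places aluminium on C3 within a five-membered alanate, and iodinolysis with retention gives the Z-iodide that fixes the geometry of the future C13=C14 bond.

**Step 11**
Reactants: 14 (Z)-3-iodobut-2-en-1-ol
Product: 15 tert-butyl{[(2Z)-3-iodobut-2-en-1-yl]oxy}dimethylsilane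
Conditions: TBSCl, imidazole, CH2Cl2, 0 °C → rt
Reagents that add atoms: tert-butyldimethylsilyl chloride CC(C)(C)[Si](C)(C)Cl
Why: Imidazole-promoted silylation protects the primary allylic alcohol without touching the alkenyl iodide.

**Step 12**
Reactants: 15 Z-iodide silyl ether
Product: 16 tert-butyldimethyl{[(2Z)-3-methylpenta-2,4-dien-1-yl]oxy}silane
Conditions: vinylmagnesium bromide (1.5 equiv), Pd(PPh3)4 (5 mol %), THF, 0 °C → rt
Reagents that add atoms: vinylmagnesium bromide C=C[Mg]Br
Why: The Kumada–Corriu coupling of an alkenyl iodide at zerovalent palladium proceeds with retention of double-bond geometry and should deliver the Z-diene.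

**Step 13**
Reactants: 11 alkenyl triflate; 16 Z-diene
Product: 18 6β-acetoxy-7α,15-bis(tert-butyldimethylsilyloxy)labda-8,13Z-diene, via primary alkyl-9-BBN borane 17 (not isolated)
Conditions: 16, 9-BBN (1.1 equiv), THF, 0 °C → rt; then 11, Pd(dppf)Cl2 (10 mol %), AsPh3 (10 mol %), aq K3PO4, DMF, 50 °C
Reagents that add atoms: none
Why: 9-BBN hydroborates only the monosubstituted terminus of the diene in the anti-Markovnikov sense, and the B-alkyl Suzuki–Miyaura coupling of the resulting primary borane with the alkenyl triflate forms C9–C11 without touching the Z-alkene or any stereocentre.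

**Step 14**
Reactants: 18 bis-silyl ether
Product: 19 (13Z)-6β-acetoxylabda-8,13-diene-7α,15-diol (CNP0183298.2)
Conditions: HF·pyridine, pyridine, THF, 0 °C → rt
Reagents that add atoms: none
Why: Fluoride-driven desilylation under buffered conditions frees both hydroxyl groups and leaves the hindered 6β-acetate in place, and acyl migration to O7 is barred by the trans-diaxial 6β,7α arrangement.

**Compound list**
1 | 2,6-dimethyl-1,4-benzoquinone | CC1=CC(=O)C=C(C)C1=O | starting material
2 | 4-methylpenta-1,3-diene | C=CC=C(C)C | starting material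
3 | (4aR,8aS)-2,5,5,8a-tetramethyl-4a,5,8,8a-tetrahydronaphthalene-1,4-dione (cis adduct) | O=C1C=C(C)C(=O)[C@@]2(C)CC=CC(C)(C)[C@@H]12 | intermediate
4 | (4aS,8aS)-2,5,5,8a-tetramethyl-4a,5,8,8a-tetrahydronaphthalene-1,4-dione (trans enedione) | O=C1C=C(C)C(=O)[C@@]2(C)CC=CC(C)(C)[C@H]12 | intermediate
5 | trans-fused 6β-hydroxy-2,7-dien-9-one | O[C@@H]1C=C(C)C(=O)[C@@]2(C)CC=CC(C)(C)[C@H]12 | intermediate
6 | trans-fused 6β-acetoxy-2,7-dien-9-one | CC(=O)O[C@@H]1C=C(C)C(=O)[C@@]2(C)CC=CC(C)(C)[C@H]12 | intermediate
7 | 6β-acetoxy-7α,8α-epoxy-2-en-9-one | CC(=O)O[C@@H]1[C@H]3O[C@@]3(C)C(=O)[C@@]2(C)CC=CC(C)(C)[C@H]12 | intermediate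
8 | 6β-acetoxy-7α-hydroxy-8α-methyl-2-en-9-one | CC(=O)O[C@@H]1[C@@H](O)[C@@H](C)C(=O)[C@@]2(C)CC=CC(C)(C)[C@H]12 | intermediate
9 | 6β-acetoxy-7α-hydroxy-8α-methyl-trans-decalin-9-one | CC(=O)O[C@@H]1[C@@H](O)[C@@H](C)C(=O)[C@@]2(C)CCCC(C)(C)[C@H]12 | intermediate
10 | 7α-TBS ether of 9 | CC(=O)O[C@@H]1[C@@H](O[Si](C)(C)C(C)(C)C)[C@@H](C)C(=O)[C@@]2(C)CCCC(C)(C)[C@H]12 | intermediate
11 | C8=C9 alkenyl triflate | CC(=O)O[C@@H]1[C@@H](O[Si](C)(C)C(C)(C)C)C(C)=C(OS(=O)(=O)C(F)(F)F)[C@@]2(C)CCCC(C)(C)[C@H]12 | intermediate
12 | but-2-yn-1-ol | CC#CCO | starting material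
13 | sodium cyclic alkenylalanate (five-membered O–Al–C3 ring, two 2-methoxyethoxy ligands; not isolated) | [Na+].CC1=CCO[Al-]1(OCCOC)OCCOC | intermediate
14 | (Z)-3-iodobut-2-en-1-ol | C/C(I)=C/CO | intermediate
15 | tert-butyl{[(2Z)-3-iodobut-2-en-1-yl]oxy}dimethylsilane | C/C(I)=C/CO[Si](C)(C)C(C)(C)C | intermediate
16 | tert-butyldimethyl{[(2Z)-3-methylpenta-2,4-dien-1-yl]oxy}silane | C=C/C(C)=C\CO[Si](C)(C)C(C)(C)C | intermediate
17 | B-[(3Z)-5-(tert-butyldimethylsilyloxy)-3-methylpent-3-en-1-yl]-9-BBN (not isolated) | CC(C)(C)[Si](C)(C)OC/C=C(C)\CCB1C2CCCC1CCC2 | intermediate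
18 | 6β-acetoxy-7α,15-bis(tert-butyldimethylsilyloxy)labda-8,13Z-diene | CC(=O)O[C@@H]1[C@@H](O[Si](C)(C)C(C)(C)C)C(C)=C(CC/C(C)=C\CO[Si](C)(C)C(C)(C)C)[C@@]2(C)CCCC(C)(C)[C@H]12 | intermediate
19 | (13Z)-6β-acetoxylabda-8,13-diene-7α,15-diol | CC(=O)O[C@@H]1[C@@H](O)C(C)=C(CC/C(C)=C\CO)[C@@]2(C)CCCC(C)(C)[C@H]12 | target

Total step count: 14. Longest linear sequence: 11 steps (steps 1–9, 13, 14).

**Steps most likely to fail**

**Step 1.** The cis-methyl group of the diene disfavours the s-cis conformer. The cycloaddition may therefore be too slow at temperatures where the catalyst stays selective, and acid-induced oligomerisation of the diene may win. The fallback sets out from 1 and activates the diene with a 2-silyloxy group.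
- Mesityl oxide is enolised kinetically (LiN(i-Pr)2, then TIPSOTf, THF, −78 °C) to 4-methyl-2-(triisopropylsilyloxy)penta-1,3-diene F1.
- Under the same catalyst F1 adds to 1, either in concert or by Mukaiyama–Michael addition and ring closure, so that the s-cis demand falls away. The same C1–C10 and C4–C5 bonds form, giving the 2-silyloxy cis adduct F2.
- CsF and PhNTf2 in DME convert the silyl enol ether into the C2 alkenyl triflate F3.
- Palladium-catalysed formate reduction (Pd(OAc)2, PPh3, HCO2H, Bu3N, DMF) comes back to the route at 3. Any C5 epimerisation on the way only anticipates step 2.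

**Step 13.** Oxidative addition and transmetalation at a triflate flanked by quaternary C10 and the C8 methyl group may be slow. Protodeboronation, β-hydride elimination or triflate hydrolysis could then take over. The fallback sets out from 11 and reverses the roles of the partners.
- A Stille coupling with the small tributyl(vinyl)stannane (Pd(PPh3)4, LiCl, THF, reflux) gives the 9-vinyl diene F4.
- 9-BBN hydroborates the terminal carbon of F4 to the C12 borane F5.
- B-alkyl Suzuki–Miyaura coupling of F5 with the unhindered Z-iodide 15 (Pd(dppf)Cl2, aq K3PO4, DMF, rt) forms C12–C13 and comes back at 18.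

**Step 2.** The thermodynamic bias for the trans fusion may be too small, or the enedione may self-condense under base. The fallback sets out from 3 and replaces equilibration by kinetic protonation.
- LiN(SiMe3)2 and TMSCl (THF, −78 °C) give the cross-conjugated C5=C6 trimethylsilyl dienol ether F6.
- Low-temperature protodesilylation (HF·pyridine, THF, −78 °C) should deliver the proton to C5 from the α face, opposite the C10 methyl group, and comes back at 4.

**Further compounds**
F1 | step 1 | 4-methyl-2-(triisopropylsilyloxy)penta-1,3-diene | C=C(O[Si](C(C)C)(C(C)C)C(C)C)C=C(C)C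
F2 | step 1 | 2-(triisopropylsilyloxy) cis adduct (5β-H, 10β-CH3) | O=C1C=C(C)C(=O)[C@@]2(C)CC(O[Si](C(C)C)(C(C)C)C(C)C)=CC(C)(C)[C@@H]12
F3 | step 1 | C2 alkenyl triflate of the cis adduct | O=C1C=C(C)C(=O)[C@@]2(C)CC(OS(=O)(=O)C(F)(F)F)=CC(C)(C)[C@@H]12
F4 | step 13 | 6β-acetoxy-7α-(tert-butyldimethylsilyloxy)-9-vinyl-8-ene | CC(=O)O[C@@H]1[C@@H](O[Si](C)(C)C(C)(C)C)C(C)=C(C=C)[C@@]2(C)CCCC(C)(C)[C@H]12
F5 | step 13 | C12 9-BBN borane of F4 | CC(=O)O[C@@H]1[C@@H](O[Si](C)(C)C(C)(C)C)C(C)=C(CCB3C4CCCC3CCC4)[C@@]2(C)CCCC(C)(C)[C@H]12
F6 | step 2 | C5=C6 trimethylsilyl dienol ether of 3 | C[Si](C)(C)OC=1C=C(C)C(=O)[C@@]2(C)CC=CC(C)(C)C=12
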